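Does the excess of right-handed substrate in this flask reach 80% by 2.5 d, and how high does it climb?

- gamma: left-handed substrate 0.50 M; right-handed substrate 0.50 M; reagent 1 M; precatalyst 0.50 mM; the very flask that is asked about, followed so far
- flask: left-handed substrate 0.50 M; reagent 1.00 M; precatalyst 0.50 mM; right-handed substrate 0.50 M; time 2.5 d

gamma run (percent of the left-handed substrate and right-handed substrate together charged)

| time / h | right-handed substrate / % | left-handed substrate / % | left-handed product / % |
|---|---|---|---|
| 2.00 | 50.2 | 46.5 | 4.0 |
| 4.00 | 48.1 | 40.0 | 9.4 |
| 6.00 | 47.7 | 34.8 | 12.6 |
| 12.0 | 44.7 | 23.7 | 25.5 |
| 25.0 | 42.3 | 10.7 | 39.6 |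

(scatter of a reading: 1 percentage point)

- free catalyst is single-handed; left-handed substrate and right-handed substrate are mirror images of each other, charged as a racemate, each of them at the stated concentration

* whether the excess of right-handed substrate over left-handed substrate among what is left of the two reaches 80% by 2.5 d (yes / no)
* the highest excess of right-handed substrate over left-handed substrate among what is left of the two up to 2.5 d

The gamma run is this same flask, followed to 25.0 h, so what separates the two is the time they are given. At that last reading the gamma run shows an excess of 59.6%.

To see further, follow one molecule of each hand. Let l and r be the fractions of the left-handed and right-handed substrate still left, each of its own charge. The selectivity factor s is ln l over ln r, and the last gamma reading puts it at 9.22, a reading that carries the scatter. While s holds, l is r raised to the power s, so the excess, (r − l)/(r + l), follows how far l has fallen, whatever the clock says.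

The wanted excess needs l down to 8.50%, which is less than the 21.4% of the gamma run at 25.0 h. Keep its average rate and you reach that l at 1.67 d, inside 2.5 d, so your answer is yes. The top then depends on how far l falls by the end.

The forecast says yes with a top of 92%, on the ground that “The slope hardly drifts, even as the reagent is consumed”.

The flask gives yes, reaching 80% at 1.88 d, with a top of 85.5%.

    free catalyst + left-handed substrate ⇌ catalyst intermediate A (K = 60.0 /M, k = 3.50 /M/s)
    free catalyst + right-handed substrate ⇌ catalyst intermediate B (K = 9.40 /M, k = 2.40 /M/s)
    reagent + catalyst intermediate A → free catalyst + left-handed product (k = 0.0280 /M/s)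
    reagent + catalyst intermediate B → free catalyst + right-handed product (k = 0.0140 /M/s)
    precatalyst ⇌ free catalyst (K = 2.40, k = 1.90 × 10⁻⁴ /s)
    free catalyst → spent catalyst (k = 5.10 × 10⁻⁵ /s)
    2 reagent → self-condensation product (k = 3.80 × 10⁻⁶ /M/s)

The flask ends with 6.0% of the charged left-handed substrate unbound, and s turns that l into an excess of 84.9%. At 0.426 d the forward binding of left-handed substrate to free catalyst alone gives a half-life of 0.090 d, short against the 2.5 d, but catalyst intermediate A then falls back 3.7 times faster than it goes on. Half of the turnover to left-handed product up to 2.5 d is done by 0.427 d, and at 2.50 d spent catalyst stands at 65.9% of the catalyst charged.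

The earlier runs and the new flask come from a simulation from invented constants.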